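## Analysis of the target

Isocardopatine (17) has one carbocycle, a cyclobutane (C1 to C4). The adjacent carbons C1 and C2 each carry an ethynyl spacer (Cα≡Cβ) that ends at C5 of a 2,2'-bithiophene (inner thiophene ring A, outer thiophene ring B). C1 and C2 are the only stereocentres. The two arms are cis, so a mirror plane makes the molecule meso (1R,2S), and only the relative configuration has to be controlled. That cis arrangement is the less stable one, and the ring offers no handle: C3 and C4 are bare methylenes. A ring construction that leaves functionality on C3 or C4 must therefore remove it again, and any carbonyl on C1 or C2 invites epimerisation to trans. The bithienylalkyne chromophores are photoreactive, the electron-rich thiophenes do not tolerate electrophilic halogen, and a cis-1,2-dialkynylcyclobutane is a 1,5-diyne set up for a [3,3]-sigmatropic shift, so the last steps must be mild and dark. The strategy rests on the two exocyclic bonds C1–Cα and C2–Cα′. They lie on the same face of neighbouring ring carbons, which is where the two new bonds of a syn 1,2-addition to cyclobutene (3) end up. If that addition delivers boron, as in the meso bis(boronate) 5, each C–B bond can be exchanged for a C–C(sp) bond with retention.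

## Retrosynthetic reasoning

**17 to 15 and 16.** The two Cβ–C5 bonds between the alkyne termini and ring A are cut first, leading to cis-1,2-diethynylcyclobutane (15) and two molecules of 5-bromo-2,2'-bithiophene (16). These sp–sp2 bonds are the most reliably made in the molecule, and cutting both uses the symmetry. The disconnection also keeps the light-sensitive chromophore out of every earlier step and keeps the thiophenes away from the electrophilic halogen used upstream. The forward reaction is a twofold Sonogashira coupling that must run at ambient temperature in the dark.

**15 to 5 and 9.** Next the ring-to-alkyne bonds C1–Cα and C2–Cα′ are cut. The ring bonds are not chosen because the ring of 15 carries nothing on C3 or C4 that could guide a cycloaddition or contraction. The exocyclic bonds, in contrast, can come from the C–B bonds of the meso bis(boronate) 5, which are configurationally stable and are replaced with retention in a 1,2-metallate shift. The two-carbon alkyne unit comes from vinyl N,N-diisopropylcarbamate (9), used as its α-lithio derivative 10. Both stereocentres are thus inherited rather than made, and no intermediate has a carbonyl next to C1 or C2. The forward reaction has to form the bis(borate) 11, move each ring carbon from boron to carbon (12), eliminate boron and halide to the bis(enol carbamate) 13, and expel carbamate under a strong amide base to the acetylide 14 and then 15.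

**5 to 3 and 4.** Both C–B bonds are cut together, leading to cyclobutene (3) and bis(pinacolato)diboron (4). A metal-catalysed diboration adds the B–B bond suprafacially, so the cis, meso relation follows from the mechanism alone. The catalyst has to be a phosphine-free zerovalent platinum complex, because phosphine ligands compete with the weakly binding alkene.

**3 to 2 to 1.** The double bond of 3 is made by base-induced elimination from cyclobutyl tosylate (2), the sulfonate of cyclobutanol (1). A bimolecular elimination is required so that the cyclobutyl cation and its rearrangements are never reached.

**9 to 6 and 7.** The O–C(O) bond of 9 is cut to lithium ethenolate (8) and N,N-diisopropylcarbamoyl chloride (7). The enolate 8 comes from tetrahydrofuran (6) by α-lithiation and cycloreversion with loss of a two-carbon alkene fragment. This gives the acetaldehyde enolate without ever handling the aldehyde.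

## Alternatives that were turned down

**Alternative 1:** The ring is cut at C1–C4 and C2–C3 into a ketene (future C3 and C4) and a cis-alkene (future C1 and C2).
- Forward key step: dichloroketene A2, generated in the flask by reductive dechlorination of its acid chloride, adds in a thermal [2+2] cycloaddition to one double bond of cyclohexa-1,4-diene A1. The product is cis-8,8-dichlorobicyclo[4.2.0]oct-3-en-7-one A3.
- Continuation: the six-membered ring is a tether for the two future arms. Removal of both chlorines and of the carbonyl would give cis-bicyclo[4.2.0]oct-3-ene A4, ozonolysis the dialdehyde A5, and enol sulfonate formation and elimination at each CH2–CHO unit the diyne 15.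
- For it: the cis relation is enforced by the ring fusion and cannot be lost, the materials are bulk chemicals, and the cycloaddition scales well. On stereochemical certainty this plan is stronger than the chosen one.
- Against it: the cycloaddition puts chlorine and oxygen on C3 and C4, the ring carbons that are bare methylenes in 17, so three operations only erase functionality. The alkyne is unveiled from an enol sulfonate whose elimination can also run through the ring C–H, giving an allene and destroying C1 or C2.
- Comparison: about five steps to 15, against four in the longest line of the chosen route. The chosen strategy offers instead that every step makes a bond that is kept, with no redox corrections on the ring.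

**Alternative 2:** The ring bond C2–C3 is made by contraction of a five-membered ring, with C2 carrying an ester that later becomes the second alkyne.
- Forward key step: photolysis of the diazoketone A6 in an alcohol triggers a Wolff rearrangement. The α-methylene migrates to the diazo carbon to give the ketene A7, and alcohol addition with protonation on the face away from the silylalkyne gives the cis ester A8 (racemic).
- Continuation: reduction to the aldehyde A9, one-carbon homologation to the alkyne and desilylation would lead to 15.
- For it: the photochemical Wolff contraction is dependable and free of organometallics, and A8 is a stable, non-volatile intermediate. On ease of handling it is stronger than the chosen route, which passes through gaseous 3 and volatile 15. The two arms are also differentiated, which would serve unsymmetrical analogues but gains nothing for the symmetric 17.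
- Against it: the cis relation comes from a kinetic protonation whose facial bias is set by a slender, linear alkyne. It then sits α to an ester and to the aldehyde A9, where base-mediated homologation can equilibrate it to trans. A6 needs diazo transfer at the more hindered of two α-positions, and the sequence from a five-membered enone runs to seven or more steps.
- Comparison: the chosen strategy replaces a kinetically set, epimerisable centre by two stereospecific migrations at carbons that are never enolisable.

**Alternative 3:** The bonds C1–C2 and C1–C4 are made by building a cyclobutanone onto an aldehyde carbon that already carries one complete arm.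
- Forward key step: the sulfonium ylide A11 adds to the carbonyl of the ynal A10 to give the oxaspiropentane A12. Lewis-acid-induced ring expansion, by shift of a cyclopropane bond to the propargylic cation, gives the cyclobutanone A13 (racemic).
- For it: it is convergent, installs one bithienylalkyne arm from the start, forms the four-membered ring in one flask and avoids volatile intermediates. In these respects it is stronger than the chosen route.
- Against it: the stereocentre of A13 is α to the ketone and labile. The carbonyl carbon must still be turned into a CH bearing the second alkynyl arm cis to the first, by alkynyl addition and deoxygenation, and for this only the small steric bias of a linear alkyne is available. The photosensitive, acid-sensitive chromophore is carried through cationic and reductive steps, and the symmetry of 17 is not used.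
- Comparison: the chosen strategy fixes cis before any arm is present, makes both arms by the same operation and introduces the chromophore only at the end.

Key step: step 5

## Route

Remark: 5, 11 to 15 and 17 are meso, so the stereodescriptors in their SMILES express only the cis relation; 3 and 15 are volatile and are handled cold, as a condensed liquid or a stock solution.

**Step 1**
Reactants: 1 cyclobutanol
Product: 2 cyclobutyl 4-methylbenzenesulfonate
Conditions: TsCl, pyridine, 0 °C to rt
Reagents that add atoms: 4-methylbenzenesulfonyl chloride, Cc1ccc(cc1)S(Cl)(=O)=O
Why: O-sulfonylation of a secondary alcohol; the C–O bond is not broken, so the cyclobutyl/cyclopropylcarbinyl cation manifold is not entered.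

**Step 2**
Reactants: 2 cyclobutyl 4-methylbenzenesulfonate
Product: 3 cyclobutene
Conditions: KOtBu, DMSO, 70 °C, N2 sweep into a −78 °C trap
Reagents that add atoms: none
Why: E2 elimination with a hindered alkoxide in a dipolar aprotic solvent; the bimolecular pathway avoids cationic ring contraction and ring opening, and the gaseous alkene leaves the mixture as it forms.

**Step 3**
Reactants: 3 cyclobutene (excess); 4 bis(pinacolato)diboron
Product: 5 cis-1,2-bis(4,4,5,5-tetramethyl-1,3,2-dioxaborolan-2-yl)cyclobutane (meso)
Conditions: Pt(dba)2 (3 mol %; dba = dibenzylideneacetone), toluene, 50 °C, sealed tube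
Reagents that add atoms: none
Why: Platinum-catalysed alkene diboration: oxidative addition of B–B to zerovalent platinum, syn insertion of the strained alkene into a Pt–B bond and C–B reductive elimination with retention put both boryl groups on one face, which sets C1 and C2 cis. Phosphine-free Pt(dba)2 is used and not Pt(PPh3)4, whose phosphine suppresses alkene coordination.

**Step 4**
Reactants: 6 tetrahydrofuran; 7 N,N-diisopropylcarbamoyl chloride
Product: 9 vinyl N,N-diisopropylcarbamate, via lithium ethenolate 8 (not isolated)
Conditions: n-BuLi, THF, rt, 16 h; then 7, DMPU, 0 °C to rt
Reagents that add atoms: none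
Why: α-Lithiation of tetrahydrofuran and [3+2] cycloreversion release ethene and the acetaldehyde enolate 8, which the hard carbamoyl chloride acylates on oxygen (O-carbamoylation of an enolate).

**Step 5**
Reactants: 5 cis-1,2-bis(4,4,5,5-tetramethyl-1,3,2-dioxaborolan-2-yl)cyclobutane; 9 vinyl N,N-diisopropylcarbamate
Product: 15 cis-1,2-diethynylcyclobutane (meso), via 1-lithiovinyl carbamate 10 (not isolated), via bis(borate) complex 11 (not isolated), via bis(iodoalkylboronate) 12 (not isolated), via bis(enol carbamate) 13 (not isolated), via dilithium bis(acetylide) 14 (not isolated)
Conditions: 9 (2.6 equiv), LiN(i-Pr)2 (2.5 equiv), THF, −78 °C; 5, −78 °C; I2, MeOH, −78 °C; NaOMe, MeOH, −78 °C to rt; solvent switch to THF; LiN(i-Pr)2 (8 equiv), −78 °C to rt; H2O, 0 °C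
Reagents that add atoms: none
Why: Deprotonation of 9 at the oxygen-bearing vinyl carbon gives 10, which adds to each Lewis-acidic boron of 5 to form the tetracoordinate bis(borate) 11. Iodine attacks the electron-rich enol carbamate double bond at its CH2 terminus, and the cyclobutyl carbon shifts from boron to the adjacent electron-poor carbon, suprafacially and therefore with retention, to give 12. Methoxide then adds to boron, and anti-elimination of boron and iodide forms the 1,1-disubstituted enol carbamate 13. Excess lithium diisopropylamide removes a terminal vinylic proton, lithium carbamate is expelled in a β-elimination, and the alkyne is held as the acetylide 14 until the aqueous quench. The closest known reaction type is the Zweifel olefination of secondary alkyl pinacol boronic esters with an α-lithiated vinyl carbamate followed by base-mediated 1,2-elimination to the terminal alkyne, here run at both boron atoms of one molecule. No ring is closed and no stereocentre is created: C1 and C2 keep the cis configuration set in step 3, the controlling element being the stereoretentive 1,2-metallate shift at each carbon. The step needs migration of the ring carbon and not of a pinacol oxygen, which is secured because alkoxy ligands on boron do not migrate and the only other carbon ligand is the acceptor. It also needs complete formation of the doubly charged complex (helped by excess 10 and lithium chelation by the carbamate carbonyl) and configurational stability under base, which holds because the ring C–H bonds are only allylic in 13 and propargylic to an acetylide in 14.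

**Step 6**
Reactants: 15 cis-1,2-diethynylcyclobutane; 16 5-bromo-2,2'-bithiophene (2.3 equiv)
Product: 17 isocardopatine, cis-1,2-bis[(2,2'-bithiophen-5-yl)ethynyl]cyclobutane (meso, 1R,2S)
Conditions: Pd(PhCN)2Cl2 (5 mol %), P(t-Bu)3 (10 mol %), CuI (4 mol %), i-Pr2NH, 1,4-dioxane, rt, dark, argon
Reagents that add atoms: none
Why: Twofold Sonogashira coupling; the bulky electron-rich phosphine lets the heteroaryl bromide undergo oxidative addition at ambient temperature, so neither a thermal [3,3] shift of the cis-dialkynylcyclobutane nor photoreaction of the chromophore is provoked, and the sp3 stereocentres are not touched.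

## Compound list

1 | cyclobutanol | OC1CCC1 | starting material
2 | cyclobutyl 4-methylbenzenesulfonate | Cc1ccc(cc1)S(=O)(=O)OC1CCC1 | intermediate
3 | cyclobutene | C1=CCC1 | intermediate
4 | bis(pinacolato)diboron | CC1(C)OB(OC1(C)C)B1OC(C)(C)C(C)(C)O1 | starting material
5 | cis-1,2-bis(4,4,5,5-tetramethyl-1,3,2-dioxaborolan-2-yl)cyclobutane (meso) | CC1(C)OB(OC1(C)C)[C@@H]1CC[C@@H]1B1OC(C)(C)C(C)(C)O1 | intermediate
6 | tetrahydrofuran | C1CCOC1 | starting material
7 | N,N-diisopropylcarbamoyl chloride | CC(C)N(C(C)C)C(Cl)=O | starting material
8 | lithium ethenolate | [Li]OC=C | intermediate
9 | vinyl N,N-diisopropylcarbamate | C=COC(=O)N(C(C)C)C(C)C | intermediate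
10 | 1-lithiovinyl N,N-diisopropylcarbamate | [Li]C(=C)OC(=O)N(C(C)C)C(C)C | intermediate
11 | dilithium cis-cyclobutane-1,2-diylbis{[1-(N,N-diisopropylcarbamoyloxy)vinyl](pinacolato)borate} | [Li+].[Li+].C=C(OC(=O)N(C(C)C)C(C)C)[B-]1(OC(C)(C)C(C)(C)O1)[C@@H]1CC[C@@H]1[B-]1(OC(C)(C)C(C)(C)O1)C(=C)OC(=O)N(C(C)C)C(C)C | intermediate
12 | cis-1,2-bis[1-(N,N-diisopropylcarbamoyloxy)-2-iodo-1-(4,4,5,5-tetramethyl-1,3,2-dioxaborolan-2-yl)ethyl]cyclobutane (mixture of diastereomers at the two boron-bearing side-chain carbons) | ICC(OC(=O)N(C(C)C)C(C)C)(B1OC(C)(C)C(C)(C)O1)[C@@H]1CC[C@@H]1C(CI)(OC(=O)N(C(C)C)C(C)C)B1OC(C)(C)C(C)(C)O1 | intermediate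
13 | cis-cyclobutane-1,2-diylbis(ethene-1,1-diyl) bis(N,N-diisopropylcarbamate) (meso) | C=C(OC(=O)N(C(C)C)C(C)C)[C@@H]1CC[C@@H]1C(=C)OC(=O)N(C(C)C)C(C)C | intermediate
14 | dilithium cis-cyclobutane-1,2-diylbis(ethynide) | [Li]C#C[C@@H]1CC[C@@H]1C#C[Li] | intermediate
15 | cis-1,2-diethynylcyclobutane (meso) | C#C[C@@H]1CC[C@@H]1C#C | intermediate
16 | 5-bromo-2,2'-bithiophene | Brc1ccc(-c2cccs2)s1 | starting material
17 | isocardopatine, cis-1,2-bis[(2,2'-bithiophen-5-yl)ethynyl]cyclobutane (meso) | C(#C[C@@H]1CC[C@@H]1C#Cc1ccc(-c2cccs2)s1)c1ccc(-c2cccs2)s1 | target

## Step count and risks

Total: 6 steps. Longest linear sequence: 5 steps (1, 2, 3, 5, 6 from cyclobutanol); step 4 is a one-step side branch.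

**Step 5 (key step).**
- Most likely failure: incomplete formation of the doubly charged bis(borate). The first anionic boron disfavours addition at its cis neighbour electrostatically and sterically, so only one arm would be alkynylated.
- Second failure mode: iodinolysis of a ring C–B(ate) bond, followed by anti-elimination of the neighbouring boron and iodide, which fragments the ring substituents back to the alkene.
- Third failure mode: in the base stage, slow epimerisation toward trans, or elimination through the ring C–H to an allene.
- Fallback: from 5, only one equivalent of 10 is used so that a singly charged mono(borate) forms. Iodine and NaOMe then give 1-[cis-2-(4,4,5,5-tetramethyl-1,3,2-dioxaborolan-2-yl)cyclobutyl]vinyl N,N-diisopropylcarbamate F2. F2 is purified and taken through a second, separate olefination cycle at the remaining boron. This comes back to the route at 13, now isolated and dried, which is eliminated with LiN(i-Pr)2 as in step 5 to give 15.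

**Step 3.**
- Most likely failure: low conversion. Insertion of a 1,2-disubstituted alkene into the Pt–B bond may be slow with the weakly Lewis-acidic pinacol diboron, β-hydride elimination from the borylcyclobutylplatinum intermediate may compete with reductive elimination, and the gaseous alkene may be lost.
- Fallback: from 3, the more electrophilic bis(catecholato)diboron is added under Pt(dba)2 to give cis-1,2-bis(1,3,2-benzodioxaborol-2-yl)cyclobutane F1. F1 is transesterified with pinacol without isolation and re-enters the route at 5.

**Step 6.**
- Most likely failure: oxidative homocoupling of the diyne at copper, stalling after the first coupling at ambient temperature, and light- or heat-induced degradation of the product during a long reaction.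
- Fallback: from 15, double deprotonation with n-BuLi at −78 °C and transmetallation with ZnCl2 give cis-1,2-bis[(chlorozincio)ethynyl]cyclobutane F3. F3 is coupled with 16 under copper-free Negishi conditions (Pd(P(t-Bu)3)2, THF, rt, dark) and comes back to the route at 17.

## Further compounds

F1 | step 3 | cis-1,2-bis(1,3,2-benzodioxaborol-2-yl)cyclobutane (meso) | c1ccc2OB(Oc2c1)[C@@H]1CC[C@@H]1B1Oc2ccccc2O1
F2 | step 5 | 1-[cis-2-(4,4,5,5-tetramethyl-1,3,2-dioxaborolan-2-yl)cyclobutyl]vinyl N,N-diisopropylcarbamate (racemic, one enantiomer drawn) | C=C(OC(=O)N(C(C)C)C(C)C)[C@@H]1CC[C@@H]1B1OC(C)(C)C(C)(C)O1
F3 | step 6 | cis-1,2-bis[(chlorozincio)ethynyl]cyclobutane | Cl[Zn]C#C[C@@H]1CC[C@@H]1C#C[Zn]Cl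
A1 | alternative 1 | cyclohexa-1,4-diene | C1=CCC=CC1
A2 | alternative 1 | dichloroketene | O=C=C(Cl)Cl
A3 | alternative 1 | cis-8,8-dichlorobicyclo[4.2.0]oct-3-en-7-one (racemic, one enantiomer drawn) | C2[C@@H]1C(Cl)(Cl)C(=O)[C@@H]1CC=C2
A4 | alternative 1 | cis-bicyclo[4.2.0]oct-3-ene | C2[C@@H]1CC[C@@H]1CC=C2
A5 | alternative 1 | cis-2,2'-(cyclobutane-1,2-diyl)diacetaldehyde | O=CC[C@@H]1CC[C@@H]1CC=O
A6 | alternative 2 | 2-diazo-3-[(triisopropylsilyl)ethynyl]cyclopentan-1-one (racemic) | O=C1CCC(C#C[Si](C(C)C)(C(C)C)C(C)C)C1=[N+]=[N-]
A7 | alternative 2 | {2-[(triisopropylsilyl)ethynyl]cyclobutylidene}methanone (ketene, racemic) | O=C=C1CCC1C#C[Si](C(C)C)(C(C)C)C(C)C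
A8 | alternative 2 | methyl cis-2-[(triisopropylsilyl)ethynyl]cyclobutane-1-carboxylate (racemic, one enantiomer drawn) | COC(=O)[C@@H]1CC[C@@H]1C#C[Si](C(C)C)(C(C)C)C(C)C
A9 | alternative 2 | cis-2-[(triisopropylsilyl)ethynyl]cyclobutane-1-carbaldehyde (racemic, one enantiomer drawn) | O=C[C@@H]1CC[C@@H]1C#C[Si](C(C)C)(C(C)C)C(C)C
A10 | alternative 3 | 3-(2,2'-bithiophen-5-yl)propynal | O=CC#Cc1ccc(-c2cccs2)s1
A11 | alternative 3 | diphenylsulfonium cyclopropylide | C1C[C-]1[S+](c1ccccc1)c1ccccc1
A12 | alternative 3 | 2-[(2,2'-bithiophen-5-yl)ethynyl]-1-oxaspiro[2.2]pentane (racemic) | C1CC12OC2C#Cc1ccc(-c2cccs2)s1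
A13 | alternative 3 | 2-[(2,2'-bithiophen-5-yl)ethynyl]cyclobutan-1-one (racemic, one enantiomer drawn) | O=C1CC[C@@H]1C#Cc1ccc(-c2cccs2)s1
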